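**Retrosynthetic overview**

1. Kadsurenin D (13) ⇐ its C7 epimer 11 by acid-mediated benzylic ionisation and reclosure; 11 ⇐ diosphenol 10 by O-methylation.
2. 10 ⇐ quinone 6 + (Z)-methylisoeugenol 8: a titanium TADDOLate-promoted formal [5+2] cycloaddition forms C5–C6 (quaternary allyl carbon to CHMe) and C1–C7 in one operation.
3. Enabling feature: C8=O lies between the bridgeheads C1 and C5, and C2(=O)–C3(OMe)=C4 joins them on the other side. The six-membered ring C1–C2–C3–C4–C5–C8 is therefore a 2-alkoxy-1,4-benzoquinone in disguise (C5–C4–C3–C2–C1 as oxygen-stabilised pentadienyl cation, C8 as spectator carbonyl), and C6(Me)–C7(Ar) is a propenylarene.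
4. 6 ⇐ 3,4-dimethoxyphenol (O-allylation, Claisen rearrangement, oxidative demethylation); 8 ⇐ (E)-methylisoeugenol (sensitised E→Z isomerisation).
5. Ring order: the six-membered carbocycle comes from the arene (dearomatised in step 3); the seven-membered ring C1–C7 and the five-membered ring C1–C8–C5–C6–C7 close together in step 5.

Key step: step 5

Assumption: one enantiomer of the TADDOLate is taken to leave open the quinone face that leads to the (1S,5S) series; it is identified by a test reaction.

**Route**

Step 1
Reactants: 1 3,4-dimethoxyphenol; 2 allyl bromide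
Product: 3 4-(allyloxy)-1,2-dimethoxybenzene
Conditions: K2CO3, acetone, reflux
Reagents that add atoms: none
Why: Williamson ether synthesis, the phenoxide displacing bromide from a primary allylic carbon; no stereocentre is formed.

Step 2
Reactants: 3 4-(allyloxy)-1,2-dimethoxybenzene
Product: 5 2-allyl-4,5-dimethoxyphenol, via ortho-dienone 4 (not isolated)
Conditions: N,N-diethylaniline, 190 °C
Reagents that add atoms: none
Why: aromatic Claisen rearrangement to the less hindered ortho carbon (para to a methoxy group) followed by tautomerisation of dienone 4; the minor 2-allyl-3,4-dimethoxy isomer should be removable by chromatography.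

Step 3
Reactants: 5 2-allyl-4,5-dimethoxyphenol
Product: 6 2-allyl-5-methoxy-1,4-benzoquinone (numbered here C1=O, C2 allyl, C4=O, C5 OMe)
Conditions: PhI(OAc)2, MeCN–H2O, 0 °C
Reagents that add atoms: water, O
Why: oxidative dearomatisation of a para-methoxyphenol, water adding para to the phenoxonium ion and the hemiketal losing methanol (oxidative demethylation), which should leave the allyl group and the second methoxy group untouched.

Step 4
Reactants: 7 (E)-methylisoeugenol, (E)-1,2-dimethoxy-4-(prop-1-en-1-yl)benzene
Product: 8 (Z)-methylisoeugenol, (Z)-1,2-dimethoxy-4-(prop-1-en-1-yl)benzene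
Conditions: fac-Ir(ppy)3 (1 mol %; ppy = 2-phenylpyridinato), MeCN, 450 nm LEDs, rt; separation on AgNO3-impregnated SiO2
Reagents that add atoms: none
Why: triplet-sensitised contra-thermodynamic E→Z isomerisation of a β-methylstyrene, in which the twisted Z isomer is the poorer energy acceptor and should accumulate; the Z geometry is what later turns the methyl group endo.

Step 5
Reactants: 6 2-allyl-5-methoxy-1,4-benzoquinone; 8 (Z)-methylisoeugenol
Product: 10 (1S,5S,6R,7S)-7-(3,4-dimethoxyphenyl)-3-hydroxy-6-methyl-5-(prop-2-en-1-yl)bicyclo[3.2.1]oct-3-ene-2,8-dione (7-endo-aryl 6-endo-methyl diosphenol), via zwitterion 9 (not isolated)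
Conditions: TiCl2(TADDOLate) (preformed, 2.5 equiv; TADDOLate = trans-2,2-dimethyl-α,α,α′,α′-tetraphenyl-1,3-dioxolane-4,5-dimethanolate, using the enantiomer that gives 10), CH2Cl2, −78 to −20 °C; aq. NaHCO3
Reagents that add atoms: none
Why: The titanium centre chelates the C4 carbonyl and the 5-OMe oxygen of 6, so that C2–C3–C4–C5–C6 of the quinone becomes an oxygen-stabilised pentadienyl cation with C1=O as spectator; the nucleophilic CHMe carbon of 8 bonds to the allyl-bearing C2 (the quaternary C5–C6 bond of the product) and the benzylic carbon is taken up by the enol-ether carbon C6 (the C1–C7 bond), giving the titanium enolate/O-methyloxocarbenium zwitterion 9, which should lose its O-methyl group to chloride and give the diosphenol on work-up. The closest known reaction type is the titanium-promoted formal [5+2] cycloaddition of 2-alkoxy-5-alkyl-1,4-benzoquinones with propenylbenzenes, which is also known in enantioselective form with TADDOLate-modified titanium. Both bonds form on one face of each partner in an intermolecular cycloaddition that closes the seven-membered ring C1–C2–C3–C4–C5–C6–C7 and, because C8 bridges its termini, the five-membered ring C1–C8–C5–C6–C7 at the same time. C5 follows from the quinone face left open by the TADDOLate and C1 is then forced by the bridge; C6 follows from the endo position that the aryl group takes over the titanium-bound dienyl unit in this reaction type, which with a Z-alkene turns the methyl group endo as well; C7 follows from the retained Z geometry (aryl cis to methyl, corrected in step 7). The step needs attack at C2 rather than at C6 or oxygen, and C-closure rather than cyclobutane or O-closure: the 5-OMe group secures both, since its chelate activates only the C4 carbonyl, whose β-carbon is C2, and it makes C6 the nucleophilic enol-ether carbon, while cyclobutane adducts formed at −78 °C should reopen to the same zwitterion on warming and collapse to the bridged product.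

Step 6
Reactants: 10 the diosphenol from step 5
Product: 11 (1S,5S,6R,7S)-7-(3,4-dimethoxyphenyl)-3-methoxy-6-methyl-5-(prop-2-en-1-yl)bicyclo[3.2.1]oct-3-ene-2,8-dione (7-epi-kadsurenin D)
Conditions: MeI, K2CO3, acetone, rt
Reagents that add atoms: iodomethane, CI
Why: O-alkylation of the acidic diosphenol, whose only possible enol points to C4 because C1 is a bridgehead, under a mild non-nucleophilic base that should spare the non-enolisable 2,8-dione; no stereocentre changes.

Step 7
Reactants: 11 7-epi-kadsurenin D
Product: 13 kadsurenin D, (1S,5S,6R,7R)-7-(3,4-dimethoxyphenyl)-3-methoxy-6-methyl-5-(prop-2-en-1-yl)bicyclo[3.2.1]oct-3-ene-2,8-dione, via benzylic cation 12 (not isolated)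
Conditions: TsOH (anhydrous, 0.2 equiv), ClCH2CH2Cl, 60 °C
Reagents that add atoms: none
Why: acid-induced reversible heterolysis of the C1–C7 bond (the ionisation that interconverts bicyclo[3.2.1]octanoid and hydrobenzofuranoid neolignans) gives the 3,4-dimethoxybenzyl cation 12, which can reclose only on the dienone face reached by the C5–C6 tether and, under thermodynamic control, should place the aryl group trans to the endo methyl group, so that C7 becomes R (exo-aryl) while C5 and C6 stay untouched and C1 re-forms as before; any 7R material already formed in step 5 converges here.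

**Compound list**

1 | 3,4-dimethoxyphenol | COc1ccc(O)cc1OC | starting material
2 | allyl bromide (3-bromoprop-1-ene) | C=CCBr | starting material
3 | 4-(allyloxy)-1,2-dimethoxybenzene | C=CCOc1ccc(OC)c(OC)c1 | intermediate
4 | 6-allyl-3,4-dimethoxycyclohexa-2,4-dien-1-one (ortho-dienone, racemic, transient) | C=CCC1C=C(OC)C(OC)=CC1=O | intermediate
5 | 2-allyl-4,5-dimethoxyphenol | C=CCc1cc(OC)c(OC)cc1O | intermediate
6 | 2-allyl-5-methoxy-1,4-benzoquinone | C=CCC1=CC(=O)C(OC)=CC1=O | intermediate
7 | (E)-methylisoeugenol | C/C=C/c1ccc(OC)c(OC)c1 | starting material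
8 | (Z)-methylisoeugenol | C/C=C\c1ccc(OC)c(OC)c1 | intermediate
9 | primary cycloadduct drawn without titanium: C3 enolate / C2 O-methyloxocarbenium zwitterion with the configuration of 10 | C=CC[C@]12C=C([O-])C(=[O+]C)[C@H](C1=O)[C@@H](c1ccc(OC)c(OC)c1)[C@H]2C | intermediate
10 | (1S,5S,6R,7S)-7-(3,4-dimethoxyphenyl)-3-hydroxy-6-methyl-5-(prop-2-en-1-yl)bicyclo[3.2.1]oct-3-ene-2,8-dione | C=CC[C@]12C=C(O)C(=O)[C@H](C1=O)[C@@H](c1ccc(OC)c(OC)c1)[C@H]2C | intermediate
11 | (1S,5S,6R,7S)-7-(3,4-dimethoxyphenyl)-3-methoxy-6-methyl-5-(prop-2-en-1-yl)bicyclo[3.2.1]oct-3-ene-2,8-dione (7-epi-kadsurenin D) | C=CC[C@]12C=C(OC)C(=O)[C@H](C1=O)[C@@H](c1ccc(OC)c(OC)c1)[C@H]2C | intermediate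
12 | ring-opened cation: 4-allyl-3-hydroxy-6-methoxycyclohexa-2,5-dien-1-one carrying at C4 the 1-(3,4-dimethoxyphenyl)propan-1-ylium-2-yl chain, quaternary carbon and CHMe configured as in 11 | C=CC[C@@]1(C=C(OC)C(=O)C=C1O)[C@H](C)[CH+]c1ccc(OC)c(OC)c1 | intermediate
13 | kadsurenin D, (1S,5S,6R,7R)-7-(3,4-dimethoxyphenyl)-3-methoxy-6-methyl-5-(prop-2-en-1-yl)bicyclo[3.2.1]oct-3-ene-2,8-dione (7-exo-aryl, 6-endo-methyl) | C=CC[C@]12C=C(OC)C(=O)[C@H](C1=O)[C@H](c1ccc(OC)c(OC)c1)[C@H]2C | target

**Step count and risks**

Total step count: 7. Longest linear sequence: 6 steps (steps 1, 2, 3, 5, 6, 7).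

Step 5 is the step most likely to fail. The TADDOLate may discriminate the quinone faces poorly with a Z-alkene. The alkene geometry may be lost through a reversible first bond formation, or the alkene may approach with both substituents exo, either of which would set C6 wrongly. The benzylic cation may also be diverted into cyclobutane or oxygen-closed adducts. The fallback gives up asymmetric induction for the acid-catalysed quinone monoketal–propenylarene cycloaddition followed by resolution. It sets out from 5: oxidation with PhI(OAc)2 in MeOH should give 2-allyl-4,4,5-trimethoxycyclohexa-2,5-dien-1-one F1. F1 and 8 with catalytic CF3SO3H in MeCN (−30 °C to rt) ionise to the dimethoxyphenoxonium-type cation, which the alkene attacks at the allyl-bearing carbon; the ketal carbon keeps one methoxy group as C3–OMe, so no methylation is needed, and the acidic medium should equilibrate the benzylic centre to the trans series. The racemate is resolved by preparative HPLC on a cellulose tris(3,5-dimethylphenylcarbamate) phase, ent-kadsurenin D F2 is discarded, and the route is rejoined at 13.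

Step 7 is the second risk. Heterolysis of the C1–C7 carbon–carbon bond may be too slow, the terminal allyl alkene may be protonated, or the equilibrium may stall at oxygen-closed isomers. The fallback corrects the benzylic centre through the more labile carbon–oxygen bond instead. It sets out from 6 and 8: with a less Lewis acidic, isopropoxide-rich promoter (the TADDOLate, enantiomer chosen for F3, with added Ti(OiPr)4, warmed to 0 °C) the benzylic cation should be captured by the quinone oxygen, giving (2R,3S,3aS)-2-(3,4-dimethoxyphenyl)-5-hydroxy-3-methyl-3a-(prop-2-en-1-yl)-3,3a-dihydro-1-benzofuran-6(2H)-one F3. O-Methylation (MeI, K2CO3, acetone) should give (2R,3S,3aS)-2-(3,4-dimethoxyphenyl)-5-methoxy-3-methyl-3a-(prop-2-en-1-yl)-3,3a-dihydro-1-benzofuran-6(2H)-one F4. The known acid-catalysed hydrobenzofuranoid to bicyclo[3.2.1]octanoid rearrangement (TsOH, ClCH2CH2Cl) then ionises the benzylic C–O bond and closes C1–C7 trans to the methyl group, joining the route at 13.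

Step 4 is the third risk. Conversion may stop at the photostationary state, residual E-alkene carried into step 5 would feed the C6-epimeric series, and the styrene may photodimerise. The fallback builds the Z-alkene by alkyne semi-hydrogenation and sets out from 7. Addition of bromine (pyridinium tribromide, CH2Cl2, 0 °C) should give 4-[(1R,2S)-rel-1,2-dibromopropyl]-1,2-dimethoxybenzene F5. Double dehydrobromination (KOtBu, DMSO, 60 °C) should give 1,2-dimethoxy-4-(prop-1-yn-1-yl)benzene F6. Syn hydrogenation over Pd/CaCO3 poisoned with Pb(OAc)2 (Lindlar catalyst, quinoline, H2) returns to the route at 8.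

**Further compounds**

F1 | step 5 | 2-allyl-4,4,5-trimethoxycyclohexa-2,5-dien-1-one | C=CCC1=CC(OC)(OC)C(OC)=CC1=O
F2 | step 5 | ent-kadsurenin D, (1R,5R,6S,7S) | C=CC[C@@]12C=C(OC)C(=O)[C@@H](C1=O)[C@@H](c1ccc(OC)c(OC)c1)[C@@H]2C
F3 | step 7 | (2R,3S,3aS)-2-(3,4-dimethoxyphenyl)-5-hydroxy-3-methyl-3a-(prop-2-en-1-yl)-3,3a-dihydro-1-benzofuran-6(2H)-one | C=CC[C@]12C=C(O)C(=O)C=C1O[C@@H](c1ccc(OC)c(OC)c1)[C@H]2C
F4 | step 7 | (2R,3S,3aS)-2-(3,4-dimethoxyphenyl)-5-methoxy-3-methyl-3a-(prop-2-en-1-yl)-3,3a-dihydro-1-benzofuran-6(2H)-one | C=CC[C@]12C=C(OC)C(=O)C=C1O[C@@H](c1ccc(OC)c(OC)c1)[C@H]2C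
F5 | step 4 | 4-[(1R,2S)-rel-1,2-dibromopropyl]-1,2-dimethoxybenzene (racemic, one enantiomer drawn) | C[C@H](Br)[C@H](Br)c1ccc(OC)c(OC)c1
F6 | step 4 | 1,2-dimethoxy-4-(prop-1-yn-1-yl)benzene | CC#Cc1ccc(OC)c(OC)c1
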